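**Retrosynthetic overview**
- Target ⇐ O‑demethylation of the (Z)‑5‑alkylidene methyl tetronate ⇐ aldol addition/dehydration of lithiated 4‑methoxy‑3‑methylfuran‑2(5H)‑one with the C16 (2R)‑2‑methyl aldehyde.
- C16 aldehyde ⇐ methyl ester ⇐ SN2 coupling (inversion) of a C11 dienyl Grignard reagent with the triflate of methyl (R)‑lactate; this sets the 2R centre.
- C11 (E,E)‑dienoate ⇐ Johnson–Claisen [3,3] rearrangement of a bis‑allylic dienol: the key C–C bond, the E‑trisubstituted alkene and the conjugated diene in one step.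
- Dienol ⇐ isopropenyl Grignard + (E)‑enal ⇐ cross‑metathesis of (S)‑3‑(4‑methylhex‑5‑enyl)furan ⇐ 3‑bromofuran + (S)‑β‑citronellene; this supplies the 10S centre.
- Rings: neither is built. The furan enters first (as 3‑bromofuran), the butenolide last (as 3‑methyltetronic acid).

Assumption: the SMILES is read as (5Z)‑5‑[(2R,6E,8E,10S)‑13‑(furan‑3‑yl)‑2,6,10‑trimethyltrideca‑6,8‑dien‑1‑ylidene]‑4‑hydroxy‑3‑methylfuran‑2(5H)‑one; compounds 1, 5, 15 and 20 are taken as catalogue compounds.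

**Step 1**
Reactants: 1 (S)‑β‑citronellene [(3S)‑3,7‑dimethylocta‑1,6‑diene]
Product: 3 (S)‑4‑methylhex‑5‑en‑1‑ol, via (S)‑4‑methylhex‑5‑enal 2 (not isolated)
Conditions: O3 (1.0 equiv, Sudan Red 7B end point), CH2Cl2/MeOH, −78 °C; then NaBH4 (excess), −78 → 0 °C
Reagents that add atoms: ozone, [O-][O+]=O
Why: Chemoselective ozonolysis with reductive work‑up: the trisubstituted alkene reacts far faster than the vinyl group, and the stereocentre bought in 1 is not touched.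

**Step 2**
Reactants: 3 (S)‑4‑methylhex‑5‑en‑1‑ol
Product: 4 (S)‑6‑iodo‑3‑methylhex‑1‑ene
Conditions: I2, PPh3, imidazole, CH2Cl2, 0 °C → rt
Reagents that add atoms: iodine, II
Why: Appel‑type iodination of a primary alcohol through the alkoxyphosphonium ion (SN2 at a carbon remote from the stereocentre).

**Step 3**
Reactants: 4 (S)‑6‑iodo‑3‑methylhex‑1‑ene; 5 3‑bromofuran
Product: 7 3‑[(4S)‑4‑methylhex‑5‑en‑1‑yl]furan, via alkylzinc iodide 6 (not isolated)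
Conditions: Zn dust, LiCl, THF, 40 °C; then 5, Pd(OAc)2 (2 mol %), SPhos (4 mol %), THF, 25 °C
Reagents that add atoms: none
Why: Zinc insertion into the primary C–I bond followed by Negishi sp3–sp2 cross‑coupling; the bulky biarylphosphine suppresses β‑hydride elimination, and the vinyl group and stereocentre are spectators.

**Step 4**
Reactants: 7 3‑[(4S)‑4‑methylhex‑5‑en‑1‑yl]furan
Product: 8 (2E,4S)‑7‑(furan‑3‑yl)‑4‑methylhept‑2‑enal
Conditions: crotonaldehyde (5 equiv), second‑generation Hoveyda–Grubbs catalyst RuCl2(SIMes)(=CHC6H4‑2‑O‑i‑Pr) (3 mol %), CH2Cl2, 40 °C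
Reagents that add atoms: (E)‑but‑2‑enal (crotonaldehyde), C/C=C/C=O
Why: Olefin cross‑metathesis of a terminal alkene with an excess of enal is E‑selective and leaves the allylic stereocentre unchanged.

**Step 5**
Reactants: 8 (2E,4S)‑7‑(furan‑3‑yl)‑4‑methylhept‑2‑enal
Product: 9 (4E,6S)‑9‑(furan‑3‑yl)‑2,6‑dimethylnona‑1,4‑dien‑3‑ol (both C3 epimers)
Conditions: CH2=C(CH3)MgBr, THF, −78 °C; aq. NH4Cl
Reagents that add atoms: prop‑1‑en‑2‑ylmagnesium bromide, CC(=C)[Mg]Br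
Why: 1,2‑Grignard addition to the enal; the new carbinol centre is deliberately uncontrolled because step 6 destroys it.

**Step 6** (key step)
Reactants: 9 (4E,6S)‑9‑(furan‑3‑yl)‑2,6‑dimethylnona‑1,4‑dien‑3‑ol
Product: 12 ethyl (4E,6E,8S)‑11‑(furan‑3‑yl)‑4,8‑dimethylundeca‑4,6‑dienoate, via mixed orthoester 10 (not isolated), via ketene acetal 11 (not isolated)
Conditions: MeC(OEt)3 (8 equiv), EtCO2H (5 mol %), 135–140 °C, EtOH distilled off
Reagents that add atoms: triethyl orthoacetate, CCOC(C)(OCC)OCC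
Why: Johnson–Claisen [3,3]‑sigmatropic rearrangement through a chair transition state with the alkenyl substituent equatorial, which forms the new C–C bond at the unsubstituted CH2 terminus of the isopropenyl group, gives the 4E trisubstituted alkene in conjugation with the 6E alkene, erases the carbinol centre and leaves C8 untouched.

**Step 7**
Reactants: 12 ethyl (4E,6E,8S)‑11‑(furan‑3‑yl)‑4,8‑dimethylundeca‑4,6‑dienoate
Product: 13 (4E,6E,8S)‑11‑(furan‑3‑yl)‑4,8‑dimethylundeca‑4,6‑dien‑1‑ol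
Conditions: LiAlH4, Et2O, 0 °C
Reagents that add atoms: none
Why: Hydride reduction of the ester to the primary alcohol; the diene and the furan are inert to LiAlH4.

**Step 8**
Reactants: 13 (4E,6E,8S)‑11‑(furan‑3‑yl)‑4,8‑dimethylundeca‑4,6‑dien‑1‑ol
Product: 14 3‑[(4S,5E,7E)‑11‑bromo‑4,8‑dimethylundeca‑5,7‑dien‑1‑yl]furan
Conditions: CBr4, PPh3, CH2Cl2, 0 °C
Reagents that add atoms: tetrabromomethane, BrC(Br)(Br)Br
Why: Appel bromination under neutral conditions that the diene and the furan tolerate.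

**Step 9**
Reactants: 15 methyl (R)‑lactate [methyl (2R)‑2‑hydroxypropanoate]
Product: 16 methyl (2R)‑2‑{[(trifluoromethyl)sulfonyl]oxy}propanoate
Conditions: Tf2O, 2,6‑lutidine, CH2Cl2, −78 → 0 °C; used at once
Reagents that add atoms: trifluoromethanesulfonic anhydride, FC(F)(F)S(=O)(=O)OS(=O)(=O)C(F)(F)F
Why: O‑sulfonylation without breaking the C–O bond (retention) turns the lactate hydroxyl into a leaving group.

**Step 10**
Reactants: 14 3‑[(4S,5E,7E)‑11‑bromo‑4,8‑dimethylundeca‑5,7‑dien‑1‑yl]furan; 16 methyl (2R)‑2‑{[(trifluoromethyl)sulfonyl]oxy}propanoate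
Product: 18 methyl (2R,6E,8E,10S)‑13‑(furan‑3‑yl)‑2,6,10‑trimethyltrideca‑6,8‑dienoate, via Grignard reagent 17 (not isolated)
Conditions: Mg, THF, 35 °C; then added to 16 (1.3 equiv), ZnCl2 (5 mol %), THF, 0 °C
Reagents that add atoms: none
Why: Zinc‑catalysed sp3–sp3 coupling in which a triorganozincate displaces the α‑triflate by SN2 with clean inversion, so the C2 centre comes from lactate; the descriptor stays R only because the CIP priorities change.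

**Step 11**
Reactants: 18 methyl (2R,6E,8E,10S)‑13‑(furan‑3‑yl)‑2,6,10‑trimethyltrideca‑6,8‑dienoate
Product: 19 (2R,6E,8E,10S)‑13‑(furan‑3‑yl)‑2,6,10‑trimethyltrideca‑6,8‑dienal
Conditions: i‑Bu2AlH (1.1 equiv), CH2Cl2, −78 °C; aq. KNaC4H4O6; used crude
Reagents that add atoms: none
Why: Partial ester reduction stops at the tetrahedral aluminium hemiacetal at −78 °C, and the α‑stereocentre does not epimerise under these cold, non‑basic conditions.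

**Step 12**
Reactants: 20 3‑methyltetronic acid [4‑hydroxy‑3‑methylfuran‑2(5H)‑one]
Product: 21 4‑methoxy‑3‑methylfuran‑2(5H)‑one
Conditions: Me2SO4, K2CO3, acetone, reflux
Reagents that add atoms: dimethyl sulfate, COS(=O)(=O)OC
Why: O‑methylation of the vinylogous acid masks the acidic OH so that C5 can be lithiated.

**Step 13**
Reactants: 21 4‑methoxy‑3‑methylfuran‑2(5H)‑one; 19 (2R,6E,8E,10S)‑13‑(furan‑3‑yl)‑2,6,10‑trimethyltrideca‑6,8‑dienal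
Product: 23 5‑[(2R,6E,8E,10S)‑13‑(furan‑3‑yl)‑1‑hydroxy‑2,6,10‑trimethyltrideca‑6,8‑dien‑1‑yl]‑4‑methoxy‑3‑methylfuran‑2(5H)‑one (diastereomer mixture at C5 and C1′), via lithiated tetronate 22 (not isolated)
Conditions: LiN(i‑Pr)2 (commercial solution), THF, −78 °C; then 19, −78 °C; AcOH quench at −78 °C
Reagents that add atoms: none
Why: Vinylogous (γ) deprotonation at C5 and aldol addition to the aldehyde; the two new centres are uncontrolled and removed in step 14, while C2′ is safe at −78 °C.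

**Step 14**
Reactants: 23 aldol adduct
Product: 25 (5Z)‑5‑[(2R,6E,8E,10S)‑13‑(furan‑3‑yl)‑2,6,10‑trimethyltrideca‑6,8‑dien‑1‑ylidene]‑4‑methoxy‑3‑methylfuran‑2(5H)‑one, via mesylate 24 (not isolated)
Conditions: MsCl, Et3N, CH2Cl2, 0 °C; then DBU, 0 °C → rt (short contact); minor E isomer removed by chromatography
Reagents that add atoms: none
Why: Mesylation then E1cB elimination through the acidic C5–H gives mainly the Z‑alkylidene butenolide, because the E isomer suffers allylic strain between the side chain and the 4‑OMe group.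

**Step 15**
Reactants: 25 (5Z)‑methyl tetronate
Product: 26 (5Z)‑5‑[(2R,6E,8E,10S)‑13‑(furan‑3‑yl)‑2,6,10‑trimethyltrideca‑6,8‑dien‑1‑ylidene]‑4‑hydroxy‑3‑methylfuran‑2(5H)‑one (target)
Conditions: n‑PrSLi (from n‑PrSH, n‑BuLi), HMPA, 25 °C; then 1 M HCl
Reagents that add atoms: none
Why: SN2 O‑demethylation of the vinylogous methyl ester by thiolate gives the tetronate anion, which resists further attack; acidification releases the tetronic acid with both stereocentres and all three alkene geometries intact.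

**Compound list**
1 | (S)‑β‑citronellene, (3S)‑3,7‑dimethylocta‑1,6‑diene | C=C[C@@H](C)CCC=C(C)C | starting material
2 | (S)‑4‑methylhex‑5‑enal | C=C[C@@H](C)CCC=O | intermediate (not isolated)
3 | (S)‑4‑methylhex‑5‑en‑1‑ol | C=C[C@@H](C)CCCO | intermediate
4 | (S)‑6‑iodo‑3‑methylhex‑1‑ene | C=C[C@@H](C)CCCI | intermediate
5 | 3‑bromofuran | Brc1ccoc1 | starting material
6 | [(4S)‑4‑methylhex‑5‑en‑1‑yl]zinc iodide | C=C[C@@H](C)CCC[Zn]I | intermediate (not isolated)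
7 | 3‑[(4S)‑4‑methylhex‑5‑en‑1‑yl]furan | C=C[C@@H](C)CCCc1ccoc1 | intermediate
8 | (2E,4S)‑7‑(furan‑3‑yl)‑4‑methylhept‑2‑enal | O=C/C=C/[C@@H](C)CCCc1ccoc1 | intermediate
9 | (4E,6S)‑9‑(furan‑3‑yl)‑2,6‑dimethylnona‑1,4‑dien‑3‑ol (C3 epimers) | C=C(C)C(O)/C=C/[C@@H](C)CCCc1ccoc1 | intermediate
10 | 3‑[(4S,5E)‑7‑(1,1‑diethoxyethoxy)‑4,8‑dimethylnona‑5,8‑dien‑1‑yl]furan | CCOC(C)(OCC)OC(C(C)=C)/C=C/[C@@H](C)CCCc1ccoc1 | intermediate (not isolated)
11 | 3‑[(4S,5E)‑7‑[(1‑ethoxyethenyl)oxy]‑4,8‑dimethylnona‑5,8‑dien‑1‑yl]furan | CCOC(=C)OC(C(C)=C)/C=C/[C@@H](C)CCCc1ccoc1 | intermediate (not isolated)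
12 | ethyl (4E,6E,8S)‑11‑(furan‑3‑yl)‑4,8‑dimethylundeca‑4,6‑dienoate | CCOC(=O)CC/C(C)=C/C=C/[C@@H](C)CCCc1ccoc1 | intermediate
13 | (4E,6E,8S)‑11‑(furan‑3‑yl)‑4,8‑dimethylundeca‑4,6‑dien‑1‑ol | OCCC/C(C)=C/C=C/[C@@H](C)CCCc1ccoc1 | intermediate
14 | 3‑[(4S,5E,7E)‑11‑bromo‑4,8‑dimethylundeca‑5,7‑dien‑1‑yl]furan | BrCCC/C(C)=C/C=C/[C@@H](C)CCCc1ccoc1 | intermediate
15 | methyl (R)‑lactate, methyl (2R)‑2‑hydroxypropanoate | C[C@@H](O)C(=O)OC | starting material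
16 | methyl (2R)‑2‑{[(trifluoromethyl)sulfonyl]oxy}propanoate | C[C@@H](OS(=O)(=O)C(F)(F)F)C(=O)OC | intermediate
17 | [(4E,6E,8S)‑11‑(furan‑3‑yl)‑4,8‑dimethylundeca‑4,6‑dien‑1‑yl]magnesium bromide | Br[Mg]CCC/C(C)=C/C=C/[C@@H](C)CCCc1ccoc1 | intermediate (not isolated)
18 | methyl (2R,6E,8E,10S)‑13‑(furan‑3‑yl)‑2,6,10‑trimethyltrideca‑6,8‑dienoate | COC(=O)[C@H](C)CCC/C(C)=C/C=C/[C@@H](C)CCCc1ccoc1 | intermediate
19 | (2R,6E,8E,10S)‑13‑(furan‑3‑yl)‑2,6,10‑trimethyltrideca‑6,8‑dienal | O=C[C@H](C)CCC/C(C)=C/C=C/[C@@H](C)CCCc1ccoc1 | intermediate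
20 | 3‑methyltetronic acid, 4‑hydroxy‑3‑methylfuran‑2(5H)‑one | CC1=C(O)COC1=O | starting material
21 | 4‑methoxy‑3‑methylfuran‑2(5H)‑one | CC1=C(OC)COC1=O | intermediate
22 | lithium 4‑methoxy‑3‑methylfuran‑2‑olate (C5‑lithiated 21) | [Li+].[O-]c1occ(OC)c1C | intermediate (not isolated)
23 | 5‑[(2R,6E,8E,10S)‑13‑(furan‑3‑yl)‑1‑hydroxy‑2,6,10‑trimethyltrideca‑6,8‑dien‑1‑yl]‑4‑methoxy‑3‑methylfuran‑2(5H)‑one | CC1=C(OC)C(OC1=O)C(O)[C@H](C)CCC/C(C)=C/C=C/[C@@H](C)CCCc2ccoc2 | intermediate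
24 | (2R,6E,8E,10S)‑13‑(furan‑3‑yl)‑1‑(3‑methoxy‑4‑methyl‑5‑oxo‑2,5‑dihydrofuran‑2‑yl)‑2,6,10‑trimethyltrideca‑6,8‑dien‑1‑yl methanesulfonate | CC1=C(OC)C(OC1=O)C(OS(C)(=O)=O)[C@H](C)CCC/C(C)=C/C=C/[C@@H](C)CCCc2ccoc2 | intermediate (not isolated)
25 | (5Z)‑5‑[(2R,6E,8E,10S)‑13‑(furan‑3‑yl)‑2,6,10‑trimethyltrideca‑6,8‑dien‑1‑ylidene]‑4‑methoxy‑3‑methylfuran‑2(5H)‑one | CC1=C(OC)/C(=C/[C@H](C)CCC/C(C)=C/C=C/[C@@H](C)CCCc2ccoc2)OC1=O | intermediate
26 | (5Z)‑5‑[(2R,6E,8E,10S)‑13‑(furan‑3‑yl)‑2,6,10‑trimethyltrideca‑6,8‑dien‑1‑ylidene]‑4‑hydroxy‑3‑methylfuran‑2(5H)‑one | CC1=C(O)/C(=C/[C@H](C)CCC/C(C)=C/C=C/[C@@H](C)CCCc2ccoc2)OC1=O | target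

**Step count**
Total: 15 steps. Longest linear sequence: 13 steps (1–8, 10, 11, 13, 14, 15); steps 9 and 12 are one‑step side branches.

**Steps most likely to fail, with fallbacks**

Step 6 (Johnson–Claisen on a bis‑allylic alcohol). The hot, weakly acidic conditions can ionise the dienol or let some rearrangement leak through the other alkene. The fallback keeps the same [3,3] bond formation but runs it under basic, non‑ionising conditions. It sets out from 9 and comes back at 13. Compound 9 is acetylated (Ac2O, pyridine, DMAP) to (4E,6S)‑9‑(furan‑3‑yl)‑2,6‑dimethylnona‑1,4‑dien‑3‑yl acetate F1. Treatment with LiN(i‑Pr)2, Me3SiCl and Et3N in THF at −78 °C gives the silyl ketene acetal 3‑[(4S,5E)‑4,8‑dimethyl‑7‑({1‑[(trimethylsilyl)oxy]ethenyl}oxy)nona‑5,8‑dien‑1‑yl]furan F2. On warming to 25–50 °C this undergoes Ireland–Claisen rearrangement to trimethylsilyl (4E,6E,8S)‑11‑(furan‑3‑yl)‑4,8‑dimethylundeca‑4,6‑dienoate F3. Aqueous work‑up gives (4E,6E,8S)‑11‑(furan‑3‑yl)‑4,8‑dimethylundeca‑4,6‑dienoic acid F4, which LiAlH4 reduces directly to 13.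

Step 10 (late sp3–sp3 coupling next to an ester). Carbonyl attack or enolisation/elimination of the α‑triflyloxy ester could compete. The fallback uses an electrophile at the alcohol oxidation level. It sets out from 14 (through Grignard reagent 17) and comes back at 19, bypassing 18 and step 11. Purchased (R)‑propane‑1,2‑diol is silylated (t‑BuMe2SiCl, imidazole) to (2R)‑1‑[(tert‑butyldimethylsilyl)oxy]propan‑2‑ol F5 and tosylated (TsCl, pyridine) to (2R)‑1‑[(tert‑butyldimethylsilyl)oxy]propan‑2‑yl 4‑methylbenzenesulfonate F6. Grignard reagent 17 displaces the secondary tosylate with inversion (CuI, TMEDA, LiOMe, THF, 0 °C) to give tert‑butyl{[(2R,6E,8E,10S)‑13‑(furan‑3‑yl)‑2,6,10‑trimethyltrideca‑6,8‑dien‑1‑yl]oxy}dimethylsilane F7. Bu4NF gives (2R,6E,8E,10S)‑13‑(furan‑3‑yl)‑2,6,10‑trimethyltrideca‑6,8‑dien‑1‑ol F8, and Dess–Martin periodinane oxidises it to 19. This displacement at an unactivated secondary centre is slower than the main step, so it is a reserve rather than an equal alternative.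

Step 15 (thiolate demethylation of a polyunsaturated tetronate). Conjugate addition or addition–elimination at C4 may compete. The fallback replaces the methyl ether by a fluoride‑labile ether. It sets out from 20 and 19 and comes back at 26. Mitsunobu etherification of 20 (2‑(trimethylsilyl)ethanol, PPh3, diisopropyl azodicarboxylate) gives 3‑methyl‑4‑[2‑(trimethylsilyl)ethoxy]furan‑2(5H)‑one F9. LiN(i‑Pr)2 at −78 °C gives lithium 3‑methyl‑4‑[2‑(trimethylsilyl)ethoxy]furan‑2‑olate F10, which adds to 19 to give 5‑[(2R,6E,8E,10S)‑13‑(furan‑3‑yl)‑1‑hydroxy‑2,6,10‑trimethyltrideca‑6,8‑dien‑1‑yl]‑3‑methyl‑4‑[2‑(trimethylsilyl)ethoxy]furan‑2(5H)‑one F11. MsCl/Et3N gives (2R,6E,8E,10S)‑13‑(furan‑3‑yl)‑2,6,10‑trimethyl‑1‑{4‑methyl‑5‑oxo‑3‑[2‑(trimethylsilyl)ethoxy]‑2,5‑dihydrofuran‑2‑yl}trideca‑6,8‑dien‑1‑yl methanesulfonate F12, and DBU eliminates it to (5Z)‑5‑[(2R,6E,8E,10S)‑13‑(furan‑3‑yl)‑2,6,10‑trimethyltrideca‑6,8‑dien‑1‑ylidene]‑3‑methyl‑4‑[2‑(trimethylsilyl)ethoxy]furan‑2(5H)‑one F13. Bu4NF in THF at 0 °C, then dilute acid, releases 26.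

**Further compounds**
F1 | step 6 | (4E,6S)‑9‑(furan‑3‑yl)‑2,6‑dimethylnona‑1,4‑dien‑3‑yl acetate | CC(=O)OC(C(C)=C)/C=C/[C@@H](C)CCCc1ccoc1
F2 | step 6 | 3‑[(4S,5E)‑4,8‑dimethyl‑7‑({1‑[(trimethylsilyl)oxy]ethenyl}oxy)nona‑5,8‑dien‑1‑yl]furan | C=C(O[Si](C)(C)C)OC(C(C)=C)/C=C/[C@@H](C)CCCc1ccoc1
F3 | step 6 | trimethylsilyl (4E,6E,8S)‑11‑(furan‑3‑yl)‑4,8‑dimethylundeca‑4,6‑dienoate | C[Si](C)(C)OC(=O)CC/C(C)=C/C=C/[C@@H](C)CCCc1ccoc1
F4 | step 6 | (4E,6E,8S)‑11‑(furan‑3‑yl)‑4,8‑dimethylundeca‑4,6‑dienoic acid | OC(=O)CC/C(C)=C/C=C/[C@@H](C)CCCc1ccoc1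
F5 | step 10 | (2R)‑1‑[(tert‑butyldimethylsilyl)oxy]propan‑2‑ol | C[C@@H](O)CO[Si](C)(C)C(C)(C)C
F6 | step 10 | (2R)‑1‑[(tert‑butyldimethylsilyl)oxy]propan‑2‑yl 4‑methylbenzenesulfonate | C[C@@H](OS(=O)(=O)c1ccc(C)cc1)CO[Si](C)(C)C(C)(C)C
F7 | step 10 | tert‑butyl{[(2R,6E,8E,10S)‑13‑(furan‑3‑yl)‑2,6,10‑trimethyltrideca‑6,8‑dien‑1‑yl]oxy}dimethylsilane | CC(C)(C)[Si](C)(C)OC[C@H](C)CCC/C(C)=C/C=C/[C@@H](C)CCCc1ccoc1
F8 | step 10 | (2R,6E,8E,10S)‑13‑(furan‑3‑yl)‑2,6,10‑trimethyltrideca‑6,8‑dien‑1‑ol | OC[C@H](C)CCC/C(C)=C/C=C/[C@@H](C)CCCc1ccoc1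
F9 | step 15 | 3‑methyl‑4‑[2‑(trimethylsilyl)ethoxy]furan‑2(5H)‑one | CC1=C(OCC[Si](C)(C)C)COC1=O
F10 | step 15 | lithium 3‑methyl‑4‑[2‑(trimethylsilyl)ethoxy]furan‑2‑olate | [Li+].[O-]c1occ(OCC[Si](C)(C)C)c1C
F11 | step 15 | 5‑[(2R,6E,8E,10S)‑13‑(furan‑3‑yl)‑1‑hydroxy‑2,6,10‑trimethyltrideca‑6,8‑dien‑1‑yl]‑3‑methyl‑4‑[2‑(trimethylsilyl)ethoxy]furan‑2(5H)‑one | CC1=C(OCC[Si](C)(C)C)C(OC1=O)C(O)[C@H](C)CCC/C(C)=C/C=C/[C@@H](C)CCCc2ccoc2
F12 | step 15 | (2R,6E,8E,10S)‑13‑(furan‑3‑yl)‑2,6,10‑trimethyl‑1‑{4‑methyl‑5‑oxo‑3‑[2‑(trimethylsilyl)ethoxy]‑2,5‑dihydrofuran‑2‑yl}trideca‑6,8‑dien‑1‑yl methanesulfonate | CC1=C(OCC[Si](C)(C)C)C(OC1=O)C(OS(C)(=O)=O)[C@H](C)CCC/C(C)=C/C=C/[C@@H](C)CCCc2ccoc2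
F13 | step 15 | (5Z)‑5‑[(2R,6E,8E,10S)‑13‑(furan‑3‑yl)‑2,6,10‑trimethyltrideca‑6,8‑dien‑1‑ylidene]‑3‑methyl‑4‑[2‑(trimethylsilyl)ethoxy]furan‑2(5H)‑one | CC1=C(OCC[Si](C)(C)C)/C(=C/[C@H](C)CCC/C(C)=C/C=C/[C@@H](C)CCCc2ccoc2)OC1=O
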